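In this closed flask a product cannot hold more of the starting material than the flask has lost, so while more remains than has left, the starting material leads, and to say that much I need not follow where it went.

all flasks: starting material 0.050 M; first nucleophile 0.250 M; second nucleophile 0.0500 M

| run | time |
|---|---|
| violet | 25 min |
| blue | 30 min |
| red | 40 min |

    starting material → intermediate (k1 = 0.00926 /min)
    intermediate → side product (k2 = 0.0209 /min)
    second nucleophile + intermediate → other capture product (k3 = 91.5 /M/min)
    first nucleophile + intermediate → target (k4 = 1.11 /M/min)
    first nucleophile + target ⇌ idle adduct, settled at all times (K5 = 5.67 /M)

- for target the idle adduct is counted in
- run time (violet): 25 min

- which of these there is most of at the end, counted by the starting material in it, violet (starting material / other capture product / intermediate / target)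
- which of these there is most of at the end, counted by the starting material in it, blue (starting material / other capture product / intermediate / target)
- which of these there is most of at the end, counted by the starting material in it, red (starting material / other capture product / intermediate / target)
- final amount of the leader among these, as a percentage of the starting material charged, in violet
- final amount of the leader among these, as a percentage of the starting material charged, in blue
- final amount of the leader among these, as a percentage of the starting material charged, in red

Violet, blue and red carry the same charges and differ in reading time, so red, at 40 min, is furthest along. The first step has the starting material alone on its left and no later step returns any, so I count turnovers: n = k·t, with k the constant of the first step and t the time of reading, is 0.231 in violet. It is 0.278 in blue and 0.370 in red, and the share remaining is exp(−n), which gives 79.4%, 75.7% and 69.1%.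

What remains exceeds what has left while n is under the natural logarithm of two, 0.693. Red is still under it, so by the opening rule I commit to the starting material leading in each flask.

But who comes second? In violet the intermediate has a half-life of 0.15 min by capture with the second nucleophile, against 2.5 min with the first nucleophile and 33 min to side product. Each of these is shorter than the 75 min of the starting material, so the first step is the rate-limiting step, and I expect the other capture product second.

The forecast gives violet starting material at 79.3%, blue starting material at 75.7% and red starting material at 69%, since “the starting material simply decays”.

The simulation gives violet starting material at 79.3%, blue starting material at 75.7% and red starting material at 69.0%, with the other capture product at 28.6% in red.

The lead rests on the early reading: violet left ten times as long has n = 2.31, and its starting material falls from 79.3% to 9.88%.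

Violet's neighbour read at 1.5 h has n = 0.833, so exp(−n) gives 43.5%, and what has left now exceeds what remains, so the opening rule no longer names a leader there. Computed, it holds 43.5% of starting material and 51.7% of other capture product, the two having crossed at 79.7 min.

(The numbers of this flask are assumed; no experiment stands behind them.)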